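**Strategy**

Ring B (the quinone ring) is opened at C3–C4, the bond from its only CH to the neighbouring carbonyl carbon, and at C1–C2. Ring A carries its two oxygens symmetrically at C5 and C8, so C1 and C4 are equivalent and both can come from a symmetrical 3,6-dimethoxybenzocyclobutene-1,2-dione; C2, C3 and the side chain come from a chiral 2-lithioallyl alkoxide. In the key step the derived 2-alkenyl-2-hydroxybenzocyclobutenone is heated: electrocyclic opening gives an o-quinoid vinylketene, whose 6π closure joins the ketene carbon to the alkene CH2 and delivers the complete naphthalene-1,4-diol, trapped as its triacetate. Oxidative demethylation of ring A, hydrolysis and acylation finish.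

Key step: step 7

Remark on the chemistry: the 5,8-dihydroxy-1,4-naphthoquinone core tautomerises rapidly, so its 6-substituted and 2-substituted forms are one compound; alkannin and the target are written as the 2-substituted tautomer.

**Route**

Step 1
Reactants: 1 2-bromo-1,4-dimethoxybenzene; 2 1,1-dimethoxyethene
Product: 4 2,5-dimethoxybicyclo[4.2.0]octa-1,3,5-trien-7-one (3,6-dimethoxybenzocyclobutenone), via tetramethoxy cycloadduct 3 (not isolated)
Conditions: NaNH2 (2 equiv), THF, reflux; then 1 M HCl, THF, rt
Reagents that add atoms: water, O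
Why: Elimination–addition through a benzyne: NaNH2 removes the proton flanked by Br and OMe, the symmetrical 3,6-dimethoxybenzyne is trapped by the electron-rich ketene acetal in a [2+2] cycloaddition (one regioisomer only), and mild acid hydrolysis of the strained ketal should give the ketone.

Step 2
Reactants: 4 3,6-dimethoxybenzocyclobutenone
Product: 6 2,5-dimethoxybicyclo[4.2.0]octa-1,3,5-triene-7,8-dione (3,6-dimethoxybenzocyclobutene-1,2-dione), via gem-dibromide 5 (not isolated)
Conditions: N-bromosuccinimide (2.2 equiv), dibenzoyl peroxide (cat.), PhCF3, reflux; filter; then CF3CO2Ag (2.2 equiv), MeCN/H2O, rt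
Reagents that add atoms: water, O
Why: Wohl–Ziegler radical bromination at the doubly activated (benzylic and α-keto) CH2 should give the gem-dibromide, and silver-assisted hydrolysis unmasks the second carbonyl group.

Step 3
Reactants: 7 acrolein
Product: 9 2-bromoprop-2-enal (2-bromoacrolein), via 2,3-dibromopropanal 8 (not isolated)
Conditions: Br2 (1.0 equiv), CH2Cl2, −78 to 0 °C; then Et3N (1.05 equiv), 0 °C
Reagents that add atoms: bromine, BrBr
Why: Electrophilic bromine addition to the enal followed by E1cB loss of HBr from the α-bromo aldehyde, the standard bromination–dehydrobromination route to α-bromoenals.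

Step 4
Reactants: 9 2-bromoprop-2-enal
Product: 10 (3S)-2-bromohexa-1,5-dien-3-ol
Conditions: (−)-Ipc2B(allyl) (the reagent derived from (+)-α-pinene), Et2O, −78 °C; then NaOH, H2O2, 0 °C to rt
Reagents that add atoms: (−)-B-allyldiisopinocampheylborane, C=CCB([C@@H]1C[C@@H]2C[C@H]([C@H]1C)C2(C)C)[C@@H]1C[C@@H]2C[C@H]([C@H]1C)C2(C)C
Why: Brown asymmetric allylboration through a closed chair transition state; this reagent adds to the Si face of aldehydes, which for an aldehyde substituent that outranks allyl (as with benzaldehyde) corresponds to the S carbinol, and the cyclic transition state enforces 1,2-addition.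

Step 5
Reactants: 10 (3S)-2-bromohexa-1,5-dien-3-ol
Product: 11 (3S)-2-bromo-6-methylhepta-1,5-dien-3-ol
Conditions: second-generation Grubbs catalyst (3 mol%), 2-methylbut-2-ene (large excess), CH2Cl2, 40 °C
Reagents that add atoms: 2-methylbut-2-ene, CC=C(C)C
Why: Olefin cross-metathesis of the terminal vinyl group with 2-methylbut-2-ene installs the trisubstituted prenyl terminus, while the electron-poor 1,1-disubstituted bromoalkene should be inert and the stereocentre is untouched.

Step 6
Reactants: 11 (3S)-2-bromo-6-methylhepta-1,5-dien-3-ol; 6 3,6-dimethoxybenzocyclobutene-1,2-dione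
Product: 13 8-hydroxy-8-[(3S)-3-hydroxy-6-methylhepta-1,5-dien-2-yl]-2,5-dimethoxybicyclo[4.2.0]octa-1,3,5-trien-7-one (both C8 epimers), via dilithio alkoxide 12 (not isolated)
Conditions: MeLi (1.0 equiv), then t-BuLi (2.0 equiv), Et2O, −78 °C; cannulate into 6, THF, −78 °C; AcOH, −78 °C
Reagents that add atoms: none
Why: Deprotonation and bromine–lithium exchange give the O,C-dilithio species, whose vinyllithium carbon adds once (1,2-addition of an organolithium to a non-enolisable 1,2-dione) to one of the two equivalent strained carbonyl groups; the new C8 centre forms as an inconsequential epimer mixture because it becomes sp2 in step 7, and the S centre is carried as its alkoxide.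

Step 7
Reactants: 13 alkenyl hydroxybenzocyclobutenone
Product: 16 (1S)-1-(1,4-diacetoxy-5,8-dimethoxynaphthalen-2-yl)-4-methylpent-3-en-1-yl acetate, via o-quinoid vinylketene 14 (not isolated), via naphthalene-1,4-diol 15 (not isolated)
Conditions: degassed p-xylene, 140 °C, argon; then Ac2O, pyridine, DMAP (cat.), rt
Reagents that add atoms: acetic anhydride, CC(=O)OC(C)=O
Why: Heating opens the four-membered ring of 13 by conrotatory 4π electrocyclic cleavage of the C7–C8 bond to the o-quinoid vinylketene 14, which closes by disrotatory 6π electrocyclisation between the ketene carbon (future C4) and the terminal CH2 of the 1,1-disubstituted alkene (future C3), and tautomerisation gives the aromatic diol 15. The closest known reaction type is the Moore rearrangement of 4-alkenyl-4-hydroxycyclobutenones and its benzo-fused variant leading to naphthoquinones. Ring B is closed as a six-membered ring in a 6π electrocyclic mode, driven by aromatisation of both rings. No stereocentre is created: the uncontrolled C8 centre of 13 becomes sp2, and the side-chain centre lies outside the pericyclic array and should keep its S configuration. The step needs the alkenyl group to rotate inward toward the ketene, which the strong outward preference of the hydroxyl donor secures, and it needs no regiocontrol because the dione was symmetrical. Acetylation in the same flask protects the air-sensitive diol and differentiates the two rings for the oxidation that follows.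

Step 8
Reactants: 16 triacetate
Product: 17 (1S)-1-(1,4-diacetoxy-5,8-dioxo-5,8-dihydronaphthalen-2-yl)-4-methylpent-3-en-1-yl acetate
Conditions: (NH4)2Ce(NO3)6 (2.5 equiv), MeCN/H2O, 0 °C
Reagents that add atoms: water, O
Why: Oxidative demethylation of a p-dimethoxyarene; the dimethoxy ring is the electron-rich one while the acetoxy groups deactivate the other ring, so ring A should be converted into the quinone with both new oxygens coming from water.

Step 9
Reactants: 17 quinone triacetate
Product: 18 alkannin, 5,8-dihydroxy-2-[(1S)-1-hydroxy-4-methylpent-3-en-1-yl]naphthalene-1,4-dione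
Conditions: 1 M NaOH (aq), THF, 0 °C, argon; then 1 M HCl to pH 3
Reagents that add atoms: none
Why: Saponification of the two activated aryl acetates and the secondary acetate by acyl–oxygen cleavage leaves the stereocentre untouched, and the freed dihydroxynaphthoquinone equilibrates to the tautomer drawn for alkannin.

Step 10
Reactants: 18 alkannin; 19 3-methylbut-2-enoic acid
Product: 20 alkannin β,β-dimethylacrylate, (1S)-1-(5,8-dihydroxy-1,4-dioxo-1,4-dihydronaphthalen-2-yl)-4-methylpent-3-en-1-yl 3-methylbut-2-enoate
Conditions: DCC, DMAP (cat.), CH2Cl2, 0 °C to rt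
Reagents that add atoms: none
Why: Steglich esterification acylates the secondary side-chain hydroxyl with retention (no C–O cleavage at the stereocentre), the two peri-hydroxyls being deactivated by chelation to the quinone carbonyls.

**Compound list**

1 | 2-bromo-1,4-dimethoxybenzene | COc1ccc(OC)c(Br)c1 | starting material
2 | 1,1-dimethoxyethene | C=C(OC)OC | starting material
3 | 2,5,7,7-tetramethoxybicyclo[4.2.0]octa-1,3,5-triene | COc1ccc(OC)c2c1CC2(OC)OC | intermediate
4 | 2,5-dimethoxybicyclo[4.2.0]octa-1,3,5-trien-7-one | COc1ccc(OC)c2c1CC2=O | intermediate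
5 | 8,8-dibromo-2,5-dimethoxybicyclo[4.2.0]octa-1,3,5-trien-7-one | COc1ccc(OC)c2c1C(Br)(Br)C2=O | intermediate
6 | 2,5-dimethoxybicyclo[4.2.0]octa-1,3,5-triene-7,8-dione | COc1ccc(OC)c2c1C(=O)C2=O | intermediate
7 | acrolein (prop-2-enal) | C=CC=O | starting material
8 | 2,3-dibromopropanal (racemic) | O=CC(Br)CBr | intermediate
9 | 2-bromoprop-2-enal | C=C(Br)C=O | intermediate
10 | (3S)-2-bromohexa-1,5-dien-3-ol | C=CC[C@H](O)C(Br)=C | intermediate
11 | (3S)-2-bromo-6-methylhepta-1,5-dien-3-ol | CC(C)=CC[C@H](O)C(Br)=C | intermediate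
12 | lithium (3S)-2-lithio-6-methylhepta-1,5-dien-3-olate | CC(C)=CC[C@H](O[Li])C([Li])=C | intermediate
13 | 8-hydroxy-8-[(3S)-3-hydroxy-6-methylhepta-1,5-dien-2-yl]-2,5-dimethoxybicyclo[4.2.0]octa-1,3,5-trien-7-one (C8 epimers) | CC(C)=CC[C@H](O)C(=C)C1(O)C(=O)c2c(OC)ccc(OC)c21 | intermediate
14 | o-quinoid vinylketene, {6-[(1Z,3S)-1,3-dihydroxy-6-methyl-2-methylidenehept-5-en-1-ylidene]-2,5-dimethoxycyclohexa-2,4-dien-1-ylidene}methanone (hydroxyl outward, alkenyl toward the ketene) | CC(C)=CC[C@H](O)C(=C)/C(O)=C1/C(OC)=CC=C(OC)C1=C=O | intermediate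
15 | 2-[(1S)-1-hydroxy-4-methylpent-3-en-1-yl]-5,8-dimethoxynaphthalene-1,4-diol | CC(C)=CC[C@H](O)c1cc(O)c2c(OC)ccc(OC)c2c1O | intermediate
16 | (1S)-1-(1,4-diacetoxy-5,8-dimethoxynaphthalen-2-yl)-4-methylpent-3-en-1-yl acetate | CC(C)=CC[C@H](OC(C)=O)c1cc(OC(C)=O)c2c(OC)ccc(OC)c2c1OC(C)=O | intermediate
17 | (1S)-1-(1,4-diacetoxy-5,8-dioxo-5,8-dihydronaphthalen-2-yl)-4-methylpent-3-en-1-yl acetate | CC(C)=CC[C@H](OC(C)=O)c1cc(OC(C)=O)c2C(=O)C=CC(=O)c2c1OC(C)=O | intermediate
18 | alkannin | CC(C)=CC[C@H](O)C1=CC(=O)c2c(O)ccc(O)c2C1=O | intermediate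
19 | 3-methylbut-2-enoic acid | CC(C)=CC(O)=O | starting material
20 | alkannin β,β-dimethylacrylate | CC(C)=CC[C@H](OC(=O)C=C(C)C)C1=CC(=O)c2c(O)ccc(O)c2C1=O | target

**Step count and risks**

Total: 10 steps. Longest linear sequence: 8 steps (steps 3 to 10, from acrolein 7).

Steps most likely to fail:

1. Step 6. The side-chain lithium alkoxide may add to the remaining strained ketone and trigger cleavage of the four-membered ring, or a second vinyllithium may add. The fallback sets out from 11 and comes back at 13. Compound 11 would be converted with 4-methoxybenzyl trichloroacetimidate and catalytic camphorsulfonic acid into the p-methoxybenzyl ether F1. Bromine–lithium exchange (t-BuLi, 2 equiv, Et2O, −78 °C) and addition to 6 would give the monoprotected adduct F2. DDQ in wet CH2Cl2 (pH 7 buffer) would then remove the ether and rejoin the route at 13.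

2. Step 8. Tetravalent cerium may attack the electron-rich trisubstituted alkene, or an aryl acetate may be lost before oxidation so that the wrong ring is oxidised. The fallback sets out from 6 and comes back at 18, and avoids oxidative demethylation altogether. BBr3 (CH2Cl2, −78 to 0 °C) would demethylate 6 to the dihydroxy dione F3, and TBSOTf with 2,6-lutidine would give the bis(silyl ether) F4. Addition of 12 as in step 6 would give the adduct F5, and heating in p-xylene would give the naphthalene-1,4-diol F6. Ag2O would oxidise this to the quinone F7, and HF·pyridine would remove both silyl groups to give 18.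

3. Step 2. Electrophilic bromination of the electron-rich dimethoxy ring may compete with the radical chain, or the second bromination may stall. The fallback sets out from 1 and comes back at 6, bringing in the second oxygen with the two-carbon partner. Methyl (trimethylsilyloxy)acetate, lithium diisopropylamide and Me3SiCl would give the ketene silyl acetal F8. The aryne from 1 (lithium 2,2,6,6-tetramethylpiperidide, THF, −78 °C to rt) would add to it in a [2+2] cycloaddition to give the cycloadduct F9. Dilute HCl would unmask the α-hydroxy ketone F10, and Dess–Martin periodinane would oxidise it to 6.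

**Further compounds**

F1 | step 6 | (3S)-2-bromo-3-[(4-methoxybenzyl)oxy]-6-methylhepta-1,5-diene | CC(C)=CC[C@H](OCc1ccc(OC)cc1)C(Br)=C
F2 | step 6 | 8-hydroxy-8-{(3S)-3-[(4-methoxybenzyl)oxy]-6-methylhepta-1,5-dien-2-yl}-2,5-dimethoxybicyclo[4.2.0]octa-1,3,5-trien-7-one | CC(C)=CC[C@H](OCc1ccc(OC)cc1)C(=C)C1(O)C(=O)c2c(OC)ccc(OC)c21
F3 | step 8 | 2,5-dihydroxybicyclo[4.2.0]octa-1,3,5-triene-7,8-dione | Oc1ccc(O)c2c1C(=O)C2=O
F4 | step 8 | 2,5-bis(tert-butyldimethylsilyloxy)bicyclo[4.2.0]octa-1,3,5-triene-7,8-dione | CC(C)(C)[Si](C)(C)Oc1ccc(O[Si](C)(C)C(C)(C)C)c2c1C(=O)C2=O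
F5 | step 8 | 2,5-bis(tert-butyldimethylsilyloxy)-8-hydroxy-8-[(3S)-3-hydroxy-6-methylhepta-1,5-dien-2-yl]bicyclo[4.2.0]octa-1,3,5-trien-7-one | CC(C)=CC[C@H](O)C(=C)C1(O)C(=O)c2c(O[Si](C)(C)C(C)(C)C)ccc(O[Si](C)(C)C(C)(C)C)c21
F6 | step 8 | 5,8-bis(tert-butyldimethylsilyloxy)-2-[(1S)-1-hydroxy-4-methylpent-3-en-1-yl]naphthalene-1,4-diol | CC(C)=CC[C@H](O)c1cc(O)c2c(O[Si](C)(C)C(C)(C)C)ccc(O[Si](C)(C)C(C)(C)C)c2c1O
F7 | step 8 | 5,8-bis(tert-butyldimethylsilyloxy)-2-[(1S)-1-hydroxy-4-methylpent-3-en-1-yl]naphthalene-1,4-dione | CC(C)=CC[C@H](O)C1=CC(=O)c2c(O[Si](C)(C)C(C)(C)C)ccc(O[Si](C)(C)C(C)(C)C)c2C1=O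
F8 | step 2 | 1-methoxy-1,2-bis(trimethylsilyloxy)ethene | COC(O[Si](C)(C)C)=CO[Si](C)(C)C
F9 | step 2 | 2,5,7-trimethoxy-7,8-bis(trimethylsilyloxy)bicyclo[4.2.0]octa-1,3,5-triene | COc1ccc(OC)c2c1C(O[Si](C)(C)C)C2(OC)O[Si](C)(C)C
F10 | step 2 | 8-hydroxy-2,5-dimethoxybicyclo[4.2.0]octa-1,3,5-trien-7-one | COc1ccc(OC)c2c1C(O)C2=O
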